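**Strategy.** The pyranone C ring is cut at O1–C2 and C3–C4: the C3(OH)–C4(=O) enol-ketone is treated as a masked 3-nitro-2H-chromene, the nitro group being a latent 3-hydroxyl and C4–H a latent carbonyl. Because O1 and C4 sit ortho on the phloroglucinol-derived A ring, a salicylaldehyde supplies O1, C8a, C4a and C4, and 4-methoxy-β-nitrostyrene supplies C2 (with the B ring) and C3. One oxa-Michael/Henry/dehydration annulation forms both bonds and closes the ring; alkaline peroxide then turns the nitroalkene into the flavonol. The precursor is a 2-hydroxybenzaldehyde that already carries the 7-O-prenyl ether and a MOM-protected 5-oxygen.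

Key step: step 3

Remark: the target is an achiral flavonol without stereocentres, so no enantiocontrol is needed; the C2 centre of compounds 6–10 forms racemic and is erased in step 4. "Prenyl" means 3-methylbut-2-en-1-yl throughout.

**Step 1**
Reactants: 1 2,4,6-trihydroxybenzaldehyde; 2 prenyl bromide
Product: 3 2,6-dihydroxy-4-(prenyloxy)benzaldehyde
Conditions: 2 (1.0 equiv), KHCO3 (1.1 equiv), DMF, 0 °C to rt
Reagents that add atoms: none
Why: Williamson etherification in which bicarbonate ionises only the most acidic and least hindered hydroxyl (4-OH, para to the formyl group) while the ortho hydroxyls are tied up in hydrogen bonding to the aldehyde, so one equivalent of the primary allylic bromide should alkylate O4 by SN2.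

**Step 2**
Reactants: 3 2,6-dihydroxy-4-(prenyloxy)benzaldehyde
Product: 4 2-hydroxy-6-(methoxymethoxy)-4-(prenyloxy)benzaldehyde
Conditions: MOMCl (1.1 equiv), i-Pr2NEt (1.3 equiv), CH2Cl2, 0 °C
Reagents that add atoms: chloromethyl methyl ether, COCCl
Why: Amine-base MOM etherification that should be self-limiting, because the two ortho hydroxyls of 3 are equivalent and, once one is capped, the other is locked in the hydrogen bond to the formyl oxygen and is not alkylated under these conditions.

**Step 3**
Reactants: 4 2-hydroxy-6-(methoxymethoxy)-4-(prenyloxy)benzaldehyde; 5 (E)-1-methoxy-4-(2-nitrovinyl)benzene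
Product: 8 5-(methoxymethoxy)-2-(4-methoxyphenyl)-3-nitro-7-(prenyloxy)-2H-chromene (racemic), via oxa-Michael adduct 6 (not isolated), via Henry adduct 7 (not isolated)
Conditions: 5 (1.3 equiv), DABCO (0.5 equiv), MeCN, 4 Å MS, 60 °C
Reagents that add atoms: none
Why: DABCO ionises the chelated 2-OH of 4, the phenoxide adds to the aryl-bearing β-carbon of nitroalkene 5 (oxa-Michael) to give the nitronate of 6, the nitronate carbon attacks the ortho formyl group (intramolecular Henry) to give 7, and E1cB loss of water gives the conjugated nitroalkene 8, which drains the reversible steps. The closest known reaction type is the amine-mediated tandem oxa-Michael/Henry/dehydration of salicylaldehydes and β-nitrostyrenes to 2-aryl-3-nitro-2H-chromenes. The pyran ring is closed at C3–C4 by a 6-exo-trig attack on the aldehyde C=O. The only new stereocentre (C2) forms racemic and needs no control because it becomes sp2 in step 4. Regiochemistry (aryl at C2, nitrogen at C3) is fixed by the polarity of the nitroalkene, and chemoselectivity by the substrate: the MOM cap leaves a single phenolic nucleophile and prevents a push-pull phenoxide that would deactivate the aldehyde, while the prenyl ether is inert to the amine base.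

**Step 4**
Reactants: 8 5-(methoxymethoxy)-2-(4-methoxyphenyl)-3-nitro-7-(prenyloxy)-2H-chromene
Product: 11 3-hydroxy-5-(methoxymethoxy)-2-(4-methoxyphenyl)-7-(prenyloxy)-4H-chromen-4-one, via α-nitro epoxide 9 (not isolated), via acyloin 10 (not isolated)
Conditions: 30% aq H2O2 (excess), 2 M NaOH, MeOH–THF, 0 °C to rt
Reagents that add atoms: hydrogen peroxide, OO; sodium hydroxide, [Na+].[OH-]
Why: Alkaline-peroxide oxidation of a 2-aryl-3-nitro-2H-chromene to a flavonol (Weitz–Scheffer-type nucleophilic epoxidation followed by denitration): hydroperoxide adds at C4, the nitronate closes to α-nitro epoxide 9, opening at benzylic C4 with loss of nitrite gives acyloin 10, and its enediolate is oxidised by the second equivalent of peroxide to the 3-hydroxy-4-pyranone, while the isolated prenyl alkene and the MOM acetal are inert to nucleophilic peroxide and base.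

**Step 5**
Reactants: 11 3-hydroxy-5-(methoxymethoxy)-2-(4-methoxyphenyl)-7-(prenyloxy)-4H-chromen-4-one
Product: 12 3,5-dihydroxy-2-(4-methoxyphenyl)-7-(prenyloxy)-4H-chromen-4-one (target)
Conditions: 2 M aq HCl (cat.), MeOH–THF, rt
Reagents that add atoms: none
Why: Acid-catalysed acetal exchange (MOM cleavage) in which the 5-OMOM group peri to the C4 carbonyl is unusually labile, so dilute acid at room temperature should remove it while the aryl prenyl ether and the aryl methyl ether stay intact.

**Compound list**
1 | 2,4,6-trihydroxybenzaldehyde | O=Cc1c(O)cc(O)cc1O | starting material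
2 | prenyl bromide (1-bromo-3-methylbut-2-ene) | CC(C)=CCBr | starting material
3 | 2,6-dihydroxy-4-(prenyloxy)benzaldehyde | O=Cc1c(O)cc(OCC=C(C)C)cc1O | intermediate
4 | 2-hydroxy-6-(methoxymethoxy)-4-(prenyloxy)benzaldehyde | O=Cc1c(O)cc(OCC=C(C)C)cc1OCOC | intermediate
5 | (E)-1-methoxy-4-(2-nitrovinyl)benzene (trans-4-methoxy-β-nitrostyrene) | COc1ccc(/C=C/[N+](=O)[O-])cc1 | starting material
6 | 2-(methoxymethoxy)-6-[1-(4-methoxyphenyl)-2-nitroethoxy]-4-(prenyloxy)benzaldehyde (oxa-Michael adduct, racemic) | O=Cc1c(OCOC)cc(OCC=C(C)C)cc1OC(C[N+](=O)[O-])c1ccc(OC)cc1 | intermediate (not isolated)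
7 | 5-(methoxymethoxy)-2-(4-methoxyphenyl)-3-nitro-7-(prenyloxy)chroman-4-ol (Henry adduct, racemic diastereomer mixture) | COCOc1cc(OCC=C(C)C)cc2c1C(O)C([N+](=O)[O-])C(c1ccc(OC)cc1)O2 | intermediate (not isolated)
8 | 5-(methoxymethoxy)-2-(4-methoxyphenyl)-3-nitro-7-(prenyloxy)-2H-chromene (racemic) | COCOc1cc(OCC=C(C)C)cc2c1C=C([N+](=O)[O-])C(c1ccc(OC)cc1)O2 | intermediate
9 | 3,4-epoxy-5-(methoxymethoxy)-2-(4-methoxyphenyl)-3-nitro-7-(prenyloxy)chroman (α-nitro epoxide, racemic) | COCOc1cc(OCC=C(C)C)cc2c1C1OC1([N+](=O)[O-])C(c1ccc(OC)cc1)O2 | intermediate (not isolated)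
10 | 4-hydroxy-5-(methoxymethoxy)-2-(4-methoxyphenyl)-7-(prenyloxy)chroman-3-one (acyloin, racemic) | COCOc1cc(OCC=C(C)C)cc2c1C(O)C(=O)C(c1ccc(OC)cc1)O2 | intermediate (not isolated)
11 | 3-hydroxy-5-(methoxymethoxy)-2-(4-methoxyphenyl)-7-(prenyloxy)-4H-chromen-4-one | COCOc1cc(OCC=C(C)C)cc2oc(-c3ccc(OC)cc3)c(O)c(=O)c12 | intermediate
12 | 3,5-dihydroxy-2-(4-methoxyphenyl)-7-(prenyloxy)-4H-chromen-4-one | COc1ccc(-c2oc3cc(OCC=C(C)C)cc(O)c3c(=O)c2O)cc1 | target

**Total step count:** 5
**Longest linear sequence:** 5 steps (from 1; 2 and 5 are commercial)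

**Steps most likely to fail**

1. Step 3 (key step). The oxa-Michael addition is reversible and the Henry closure must occur on an aldehyde deactivated by two alkoxy donors and by chelation, so the sequence may stall at the open adduct or divert into base-induced oligomerisation of the nitrostyrene. The fallback sets out from 4 and returns at 11, building the C ring by the chalcone route. Addition of MeMgBr (2.2 equiv, THF, 0 °C) to 4 should give the benzylic alcohol 1-[2-hydroxy-6-(methoxymethoxy)-4-(prenyloxy)phenyl]ethanol F1. MnO2 (CH2Cl2, rt) should oxidise it to the acetophenone 1-[2-hydroxy-6-(methoxymethoxy)-4-(prenyloxy)phenyl]ethanone F2. Claisen–Schmidt condensation with 4-methoxybenzaldehyde (KOH, EtOH, rt) should give the (E)-2'-hydroxychalcone F3. Algar–Flynn–Oyamada oxidation (H2O2, NaOH, MeOH, 0 °C) should then close the ring to 11.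

2. Step 4. Hydroperoxide addition at C4 may be slowed by the electron-rich A ring, and the acyloin or the flavonolate may suffer oxidative C3–C4 cleavage in alkaline peroxide. The fallback sets out from 4 and returns at 11, installing the C3 oxygen through a carbon–boron bond instead of the nitro group. Lithium (4-methoxyphenyl)acetylide (2.2 equiv, THF, −78 to 0 °C) should add to 4 to give the propargylic alcohol 1-[2-hydroxy-6-(methoxymethoxy)-4-(prenyloxy)phenyl]-3-(4-methoxyphenyl)prop-2-yn-1-ol F4. MnO2 should give the ynone F5. Et2NH-mediated 6-endo-dig oxa-Michael cyclisation should give the flavone 5-(methoxymethoxy)-2-(4-methoxyphenyl)-7-(prenyloxy)-4H-chromen-4-one F6. C3-lithiation with LDA (THF, −78 °C), trapping with B(OMe)3 and oxidation of the boronate with H2O2/AcOH should deliver 11.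

3. Step 5. Acidolysis of the aryl prenyl ether through the prenyl cation may compete with MOM cleavage. The fallback sets out from 11 and returns at 12 by accepting the loss and reinstalling the ether. The acidolysis is driven to completion (HCl, MeOH, reflux) to give the triol 3,5,7-trihydroxy-2-(4-methoxyphenyl)-4H-chromen-4-one (kaempferide) F7. Re-alkylation with 2 (1.0 equiv) and K2CO3 (1.0 equiv) in DMF at rt should then favour O7, because 7-OH is the most acidic hydroxyl, 5-OH is chelated to the carbonyl, and 3-OH is less acidic and hydrogen-bonded.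

**Further compounds**
F1 | step 3 | 1-[2-hydroxy-6-(methoxymethoxy)-4-(prenyloxy)phenyl]ethanol (racemic) | CC(O)c1c(O)cc(OCC=C(C)C)cc1OCOC
F2 | step 3 | 1-[2-hydroxy-6-(methoxymethoxy)-4-(prenyloxy)phenyl]ethanone | CC(=O)c1c(O)cc(OCC=C(C)C)cc1OCOC
F3 | step 3 | (E)-1-[2-hydroxy-6-(methoxymethoxy)-4-(prenyloxy)phenyl]-3-(4-methoxyphenyl)prop-2-en-1-one | COCOc1cc(OCC=C(C)C)cc(O)c1C(=O)/C=C/c1ccc(OC)cc1
F4 | step 4 | 1-[2-hydroxy-6-(methoxymethoxy)-4-(prenyloxy)phenyl]-3-(4-methoxyphenyl)prop-2-yn-1-ol (racemic) | COCOc1cc(OCC=C(C)C)cc(O)c1C(O)C#Cc1ccc(OC)cc1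
F5 | step 4 | 1-[2-hydroxy-6-(methoxymethoxy)-4-(prenyloxy)phenyl]-3-(4-methoxyphenyl)prop-2-yn-1-one | COCOc1cc(OCC=C(C)C)cc(O)c1C(=O)C#Cc1ccc(OC)cc1
F6 | step 4 | 5-(methoxymethoxy)-2-(4-methoxyphenyl)-7-(prenyloxy)-4H-chromen-4-one | COCOc1cc(OCC=C(C)C)cc2oc(-c3ccc(OC)cc3)cc(=O)c12
F7 | step 5 | 3,5,7-trihydroxy-2-(4-methoxyphenyl)-4H-chromen-4-one (kaempferide) | COc1ccc(-c2oc3cc(O)cc(O)c3c(=O)c2O)cc1
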